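**Plan**
- Retrosynthesis: open the hydroxylactone at its O–C(=O) bond and at its ring C3–C4 bond (glyoxylate aldol); cut the bond between the vinylidene carbon and the side-chain CH (conjugate addition of an alkenylboronate to furan-2(5H)-one); strip the two-carbon handle from C1 of the hydrindane; cut C4–C5 and C6–C7 of the cyclohexane ring; finally remove the isopropenyl and C7 carbons from 2-methylcyclopentenone.
- Enabling feature: in the six-membered ring of the trans-hydrindane, the gem-dimethyl carbon C4 and the methylene C7 (on the angular quaternary C7a) flank an unsubstituted C5–C6 ethano unit. C4 is therefore a latent tertiary radical (isopropenyl on C3a), C7 a non-enolisable aldehyde, and C5–C6 can come from a vinylphosphonium salt whose phosphorus leaves in the ring closure.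
- Forward order: cyclopentane (step 1), cyclohexene ring annulated (step 4), helpers removed (C6=C7 hydrogenated, dioxolane cleaved, step 5), C1 acetyl group, alkenylboronate, butyrolactone, aldehyde, hydroxylactone last.
- Stereochemistry: C3a from a copper-catalysed asymmetric conjugate addition; C7a from anti trapping of the enolate, which also fixes the trans fusion; C1 from α-face hydroboration opposite the angular methyl; the side-chain CH from Rh/(R)-BINAP; the two lactone carbons from an (S)-prolinol-catalysed anti aldol.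

Key step: step 4

Remark: the sense of induction of the chiral catalysts in steps 1, 11 and 14 is assigned by analogy with simpler substrates; the antipode called for is the one expected to give the drawn configuration.

**Step 1**
Reactants: 1 2-methylcyclopent-2-en-1-one; 2 isopropenylmagnesium bromide; 3 formaldehyde
Product: 5 (2R,3S)-2-(hydroxymethyl)-2-methyl-3-(prop-1-en-2-yl)cyclopentan-1-one, via magnesium enolate 4 (not isolated)
Conditions: Cu(OTf)2 (3 mol %), chiral hydroxyalkyl-imidazolinium NHC precursor (4 mol %, antipode giving the 3S adduct), Et2O, −30 °C; then HCHO gas (cracked paraformaldehyde), −78 → −20 °C; H2O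
Reagents that add atoms: isopropenylmagnesium bromide, CC(=C)[Mg]Br; formaldehyde, C=O
Why: Copper-catalysed asymmetric conjugate addition of the alkenyl Grignard reagent sets C3 under ligand control, and the tetrasubstituted enolate 4 should add to formaldehyde anti to the new isopropenyl group, which places methyl cis and CH2OH trans to it.

**Step 2**
Reactants: 5 (2R,3S)-2-(hydroxymethyl)-2-methyl-3-(prop-1-en-2-yl)cyclopentan-1-one; 6 ethane-1,2-diol
Product: 7 [(6R,7S)-6-methyl-7-(prop-1-en-2-yl)-1,4-dioxaspiro[4.4]nonan-6-yl]methanol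
Conditions: 6 (5 equiv), PPTS (10 mol %), benzene, reflux, Dean–Stark
Reagents that add atoms: ethane-1,2-diol, OCCO
Why: Acid-catalysed ketalisation with azeotropic removal of water masks the ketone, so that it can later neither react with the ylide nor take part in a bridged closure; no stereocentre is touched.

**Step 3**
Reactants: 7 [(6R,7S)-6-methyl-7-(prop-1-en-2-yl)-1,4-dioxaspiro[4.4]nonan-6-yl]methanol
Product: 8 (6R,7S)-6-methyl-7-(prop-1-en-2-yl)-1,4-dioxaspiro[4.4]nonane-6-carbaldehyde
Conditions: Dess–Martin periodinane, CH2Cl2, 0 °C → rt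
Reagents that add atoms: none
Why: Dess–Martin oxidation of the neopentyl primary alcohol gives an aldehyde that cannot enolise because it sits on the quaternary carbon.

**Step 4**
Reactants: 8 (6R,7S)-6-methyl-7-(prop-1-en-2-yl)-1,4-dioxaspiro[4.4]nonane-6-carbaldehyde; 9 triphenyl(vinyl)phosphonium bromide
Product: 12 (3'aS,7'aS)-4',4',7'a-trimethyl-2',3',3'a,4',5',7'a-hexahydrospiro[1,3-dioxolane-2,1'-indene], via phosphonium salt 10 (not isolated), via phosphorus ylide 11 (not isolated)
Conditions: Fe(acac)3 (30 mol %), PhSiH3 (2.5 equiv), 9 (3 equiv), EtOH/(CH2OH)2 5:1, 60 °C; then KOtBu (4 equiv), THF, 0 → 60 °C, high dilution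
Reagents that add atoms: triphenyl(vinyl)phosphonium bromide, C=C[P+](c1ccccc1)(c1ccccc1)c1ccccc1.[Br-]
Why: Proposed new method: an iron hydride formed from Fe(acac)3 and PhSiH3 should transfer a hydrogen atom to the terminal carbon of the isopropenyl group, and the nucleophilic tertiary radical at C4 should add to the unsubstituted terminus of the electron-poor vinylphosphonium salt 9 (C4–C5 bond); reduction of the α-phosphonio radical by divalent iron and protonation by ethanol give salt 10, which KOtBu converts into ylide 11 for an intramolecular Wittig reaction with the neopentyl aldehyde (C6=C7 bond). The closest known reaction types are the iron-mediated hydrogen-atom-transfer reductive coupling of 1,1-disubstituted alkenes with electron-poor alkenes, the hydrogen-atom-transfer radical–polar crossover annulation (Giese addition then aldol closure), and the Schweizer annulation, in which a nucleophile adds to a vinylphosphonium salt and the ylide closes a ring by Wittig olefination; what is new is a carbon radical from hydrogen-atom transfer in the role of that nucleophile. The one ring closed is the six-membered carbocycle, by attack of the ylide carbon on the exocyclic C=O (6-exo-trig addition, oxaphosphetane, loss of Ph3PO). No stereocentre is created; the trans ring fusion is inherited from the trans arrangement of the C4 arm and the formyl group set in step 1. The step needs Markovnikov hydrogen-atom transfer (secured by the single, 1,1-disubstituted alkene), capture of the radical by 9 before it is reduced (excess 9), and an electrophile that survives the radical stage and cannot enolise under base (the quaternary C7a makes the aldehyde non-enolisable, and the dioxolane keeps the C1 carbonyl out of a competing bridged closure).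

**Step 5**
Reactants: 12 (3'aS,7'aS)-4',4',7'a-trimethyl-2',3',3'a,4',5',7'a-hexahydrospiro[1,3-dioxolane-2,1'-indene]
Product: 14 (3aS,7aS)-4,4,7a-trimethyloctahydro-1H-inden-1-one, via saturated ketal 13 (not isolated)
Conditions: H2 (1 atm), Pd/C (10 wt %), EtOAc, rt; then 2 M HCl, THF, rt
Reagents that add atoms: water, O
Why: Heterogeneous hydrogenation saturates the only alkene without creating a stereocentre, and aqueous acid then hydrolyses the dioxolane, which removes both helpers of the annulation.

**Step 6**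
Reactants: 14 (3aS,7aS)-4,4,7a-trimethyloctahydro-1H-inden-1-one; 15 ethyltriphenylphosphonium bromide
Product: 16 (1Z,3aS,7aS)-1-ethylidene-4,4,7a-trimethyloctahydro-1H-indene
Conditions: 15 (4 equiv), KOtBu (4 equiv), THF, reflux
Reagents that add atoms: ethyltriphenylphosphonium bromide, CC[P+](c1ccccc1)(c1ccccc1)c1ccccc1.[Br-]
Why: Wittig olefination of the hindered cyclopentanone with the non-stabilised ylide (as for 17-oxo steroids) should give mainly the Z-ethylidene compound; the geometry is of no consequence later.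

**Step 7**
Reactants: 16 (1Z,3aS,7aS)-1-ethylidene-4,4,7a-trimethyloctahydro-1H-indene
Product: 17 (1S)-1-[(1S,3aS,7aS)-4,4,7a-trimethyloctahydro-1H-inden-1-yl]ethan-1-ol
Conditions: 9-BBN (3 equiv), THF, 60 °C; then NaOH (aq), H2O2, 0 °C → rt
Reagents that add atoms: hydrogen peroxide, OO
Why: Hydroboration–oxidation places boron on the less substituted exocyclic carbon and delivers hydrogen to C1 from the α-face opposite the angular methyl, which sets C1 with the side chain cis to that methyl.

**Step 8**
Reactants: 17 (1S)-1-[(1S,3aS,7aS)-4,4,7a-trimethyloctahydro-1H-inden-1-yl]ethan-1-ol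
Product: 18 1-[(1S,3aS,7aS)-4,4,7a-trimethyloctahydro-1H-inden-1-yl]ethan-1-one
Conditions: Dess–Martin periodinane, CH2Cl2, 0 °C → rt
Reagents that add atoms: none
Why: Dess–Martin oxidation gives the methyl ketone without epimerising C1, whose β-acetyl arrangement is also the thermodynamically preferred one.

**Step 9**
Reactants: 18 1-[(1S,3aS,7aS)-4,4,7a-trimethyloctahydro-1H-inden-1-yl]ethan-1-one; 19 N-phenylbis(trifluoromethanesulfonimide)
Product: 20 1-[(1S,3aS,7aS)-4,4,7a-trimethyloctahydro-1H-inden-1-yl]ethenyl trifluoromethanesulfonate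
Conditions: KN(SiMe3)2, THF, −78 °C; then 19, −78 → 0 °C
Reagents that add atoms: N-phenylbis(trifluoromethanesulfonimide), O=S(=O)(N(c1ccccc1)S(=O)(=O)C(F)(F)F)C(F)(F)F
Why: Kinetic deprotonation with the bulky amide occurs at the methyl group and not at the hindered tertiary C1–H, and O-triflation of the terminal enolate gives the 1,1-disubstituted enol triflate.

**Step 10**
Reactants: 20 1-[(1S,3aS,7aS)-4,4,7a-trimethyloctahydro-1H-inden-1-yl]ethenyl trifluoromethanesulfonate; 21 bis(pinacolato)diboron
Product: 22 4,4,5,5-tetramethyl-2-{1-[(1R,3aS,7aR)-4,4,7a-trimethyloctahydro-1H-inden-1-yl]ethenyl}-1,3,2-dioxaborolane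
Conditions: PdCl2(PPh3)2 (3 mol %), PPh3 (6 mol %), KOPh (1.5 equiv), toluene, 50 °C
Reagents that add atoms: bis(pinacolato)diboron, CC1(C)OB(OC1(C)C)B1OC(C)(C)C(C)(C)O1
Why: Miyaura borylation of the alkenyl triflate keeps the double bond in place and gives the alkenylboronate (the 7a descriptor changes only through the priority of boron).

**Step 11**
Reactants: 22 4,4,5,5-tetramethyl-2-{1-[(1R,3aS,7aR)-4,4,7a-trimethyloctahydro-1H-inden-1-yl]ethenyl}-1,3,2-dioxaborolane; 23 furan-2(5H)-one
Product: 24 (4R)-4-{1-[(1R,3aS,7aS)-4,4,7a-trimethyloctahydro-1H-inden-1-yl]ethenyl}oxolan-2-one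
Conditions: [Rh(OH)((R)-binap)]2 (3 mol %), 23 (3 equiv), KOH (0.2 equiv), dioxane/H2O 10:1, 50 °C
Reagents that add atoms: furan-2(5H)-one, O=C1OCC=C1
Why: Rhodium-catalysed asymmetric conjugate addition (Hayashi–Miyaura reaction) of the alkenylboronate to the butenolide forms the bond between the vinylidene carbon and the side-chain CH, and the BINAP ligand controls the face of the butenolide and so sets this stereocentre (R).

**Step 12**
Reactants: 24 (4R)-4-{1-[(1R,3aS,7aS)-4,4,7a-trimethyloctahydro-1H-inden-1-yl]ethenyl}oxolan-2-one; 25 N,O-dimethylhydroxylamine hydrochloride; 26 acetic anhydride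
Product: 28 (2R)-4-[methoxy(methyl)amino]-4-oxo-2-{1-[(1R,3aS,7aS)-4,4,7a-trimethyloctahydro-1H-inden-1-yl]ethenyl}butyl acetate, via hydroxy Weinreb amide 27 (not isolated)
Conditions: 25 (3 equiv), AlMe3 (3 equiv), CH2Cl2, 0 °C → rt; then 26, pyridine, DMAP (cat.), 0 °C
Reagents that add atoms: N,O-dimethylhydroxylamine hydrochloride, CNOC.Cl; acetic anhydride, CC(=O)OC(C)=O
Why: Aluminium-amide aminolysis opens the lactone to the Weinreb amide, and acetylation of the liberated primary alcohol in the same flask prevents relactonisation and installs the acetate of the target.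

**Step 13**
Reactants: 28 (2R)-4-[methoxy(methyl)amino]-4-oxo-2-{1-[(1R,3aS,7aS)-4,4,7a-trimethyloctahydro-1H-inden-1-yl]ethenyl}butyl acetate
Product: 29 (2R)-4-oxo-2-{1-[(1R,3aS,7aS)-4,4,7a-trimethyloctahydro-1H-inden-1-yl]ethenyl}butyl acetate
Conditions: Cp2Zr(H)Cl (1.5 equiv), THF, rt, 15 min
Reagents that add atoms: none
Why: Reduction of the tertiary amide with Cp2Zr(H)Cl stops at the aldehyde after hydrolysis and leaves the acetate and the hindered alkene untouched.

**Step 14**
Reactants: 29 (2R)-4-oxo-2-{1-[(1R,3aS,7aS)-4,4,7a-trimethyloctahydro-1H-inden-1-yl]ethenyl}butyl acetate; 30 ethyl glyoxylate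
Product: 31 ethyl (2R,3S,4R)-4-(acetoxymethyl)-3-formyl-2-hydroxy-5-[(1R,3aS,7aS)-4,4,7a-trimethyloctahydro-1H-inden-1-yl]hex-5-enoate
Conditions: (S)-α,α-bis[3,5-bis(trifluoromethyl)phenyl]prolinol (10 mol %), 30 (toluene solution, 3 equiv), MeCN, H2O (3 equiv), rt
Reagents that add atoms: ethyl glyoxylate, CCOC(=O)C=O
Why: Enamine-mediated direct cross-aldol addition of the aldehyde to the highly electrophilic glyoxylate should pass through a hydrogen-bonded anti transition state under catalyst control, which sets the two remaining stereocentres (anti aldol, 2R,3S).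

**Step 15**
Reactants: 31 ethyl (2R,3S,4R)-4-(acetoxymethyl)-3-formyl-2-hydroxy-5-[(1R,3aS,7aS)-4,4,7a-trimethyloctahydro-1H-inden-1-yl]hex-5-enoate
Product: 33 (2R)-2-[(3R,4R)-4-hydroxy-5-oxooxolan-3-yl]-3-[(1R,3aS,7aS)-4,4,7a-trimethyloctahydro-1H-inden-1-yl]but-3-en-1-yl acetate, via hydroxy ester 32 (not isolated)
Conditions: NaBH4 (1.0 equiv), EtOH, −20 °C; then TsOH·H2O (cat.), CH2Cl2, rt
Reagents that add atoms: none
Why: Borohydride reduces the aldehyde much faster than the esters, and the γ-hydroxy ester closes to the five-membered lactone under acid catalysis; the anti aldol relationship becomes the cis arrangement of hydroxyl and side chain on the ring.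

**Compound list**
1 | 2-methylcyclopent-2-en-1-one | CC1=CCCC1=O | starting material
2 | isopropenylmagnesium bromide | CC(=C)[Mg]Br | starting material
3 | formaldehyde (from paraformaldehyde) | C=O | starting material
4 | bromo{[(3S)-2-methyl-3-(prop-1-en-2-yl)cyclopent-1-en-1-yl]oxy}magnesium | CC1=C(O[Mg]Br)CC[C@H]1C(C)=C | intermediate (not isolated)
5 | (2R,3S)-2-(hydroxymethyl)-2-methyl-3-(prop-1-en-2-yl)cyclopentan-1-one | O=C1CC[C@@H](C(C)=C)[C@]1(C)CO | intermediate
6 | ethane-1,2-diol | OCCO | starting material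
7 | [(6R,7S)-6-methyl-7-(prop-1-en-2-yl)-1,4-dioxaspiro[4.4]nonan-6-yl]methanol | C1COC2(O1)CC[C@@H](C(C)=C)[C@]2(C)CO | intermediate
8 | (6R,7S)-6-methyl-7-(prop-1-en-2-yl)-1,4-dioxaspiro[4.4]nonane-6-carbaldehyde | C1COC2(O1)CC[C@@H](C(C)=C)[C@]2(C)C=O | intermediate
9 | triphenyl(vinyl)phosphonium bromide | C=C[P+](c1ccccc1)(c1ccccc1)c1ccccc1.[Br-] | starting material
10 | {3-[(6R,7S)-6-formyl-6-methyl-1,4-dioxaspiro[4.4]nonan-7-yl]-3-methylbutyl}triphenylphosphonium bromide | C1COC2(O1)CC[C@@H](C(C)(C)CC[P+](c3ccccc3)(c3ccccc3)c3ccccc3)[C@]2(C)C=O.[Br-] | intermediate (not isolated)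
11 | ylide of 10: (6R,7S)-6-methyl-7-[2-methyl-4-(triphenyl-λ5-phosphanylidene)butan-2-yl]-1,4-dioxaspiro[4.4]nonane-6-carbaldehyde | C1COC2(O1)CC[C@@H](C(C)(C)CC=P(c3ccccc3)(c3ccccc3)c3ccccc3)[C@]2(C)C=O | intermediate (not isolated)
12 | (3'aS,7'aS)-4',4',7'a-trimethyl-2',3',3'a,4',5',7'a-hexahydrospiro[1,3-dioxolane-2,1'-indene] | C1COC2(O1)CC[C@H]3C(C)(C)CC=C[C@]23C | intermediate
13 | (3'aS,7'aS)-4',4',7'a-trimethyloctahydrospiro[1,3-dioxolane-2,1'-indene] | C1COC2(O1)CC[C@H]3C(C)(C)CCC[C@]23C | intermediate (not isolated)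
14 | (3aS,7aS)-4,4,7a-trimethyloctahydro-1H-inden-1-one | O=C1CC[C@H]2C(C)(C)CCC[C@]12C | intermediate
15 | ethyltriphenylphosphonium bromide | CC[P+](c1ccccc1)(c1ccccc1)c1ccccc1.[Br-] | starting material
16 | (1Z,3aS,7aS)-1-ethylidene-4,4,7a-trimethyloctahydro-1H-indene | C/C=C1/CC[C@H]2C(C)(C)CCC[C@]12C | intermediate
17 | (1S)-1-[(1S,3aS,7aS)-4,4,7a-trimethyloctahydro-1H-inden-1-yl]ethan-1-ol | C[C@H](O)[C@H]1CC[C@H]2C(C)(C)CCC[C@]12C | intermediate
18 | 1-[(1S,3aS,7aS)-4,4,7a-trimethyloctahydro-1H-inden-1-yl]ethan-1-one | CC(=O)[C@H]1CC[C@H]2C(C)(C)CCC[C@]12C | intermediate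
19 | N-phenylbis(trifluoromethanesulfonimide) | O=S(=O)(N(c1ccccc1)S(=O)(=O)C(F)(F)F)C(F)(F)F | starting material
20 | 1-[(1S,3aS,7aS)-4,4,7a-trimethyloctahydro-1H-inden-1-yl]ethenyl trifluoromethanesulfonate | C=C(OS(=O)(=O)C(F)(F)F)[C@H]1CC[C@H]2C(C)(C)CCC[C@]12C | intermediate
21 | bis(pinacolato)diboron | CC1(C)OB(OC1(C)C)B1OC(C)(C)C(C)(C)O1 | starting material
22 | 4,4,5,5-tetramethyl-2-{1-[(1R,3aS,7aR)-4,4,7a-trimethyloctahydro-1H-inden-1-yl]ethenyl}-1,3,2-dioxaborolane | C=C(B1OC(C)(C)C(C)(C)O1)[C@H]1CC[C@H]2C(C)(C)CCC[C@]12C | intermediate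
23 | furan-2(5H)-one | O=C1OCC=C1 | starting material
24 | (4R)-4-{1-[(1R,3aS,7aS)-4,4,7a-trimethyloctahydro-1H-inden-1-yl]ethenyl}oxolan-2-one | C=C([C@H]1CC[C@H]2C(C)(C)CCC[C@]12C)[C@@H]1COC(=O)C1 | intermediate
25 | N,O-dimethylhydroxylamine hydrochloride | CNOC.Cl | starting material
26 | acetic anhydride | CC(=O)OC(C)=O | starting material
27 | (3R)-4-hydroxy-N-methoxy-N-methyl-3-{1-[(1R,3aS,7aS)-4,4,7a-trimethyloctahydro-1H-inden-1-yl]ethenyl}butanamide | C=C([C@H]1CC[C@H]2C(C)(C)CCC[C@]12C)[C@H](CO)CC(=O)N(C)OC | intermediate (not isolated)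
28 | (2R)-4-[methoxy(methyl)amino]-4-oxo-2-{1-[(1R,3aS,7aS)-4,4,7a-trimethyloctahydro-1H-inden-1-yl]ethenyl}butyl acetate | C=C([C@H]1CC[C@H]2C(C)(C)CCC[C@]12C)[C@H](COC(C)=O)CC(=O)N(C)OC | intermediate
29 | (2R)-4-oxo-2-{1-[(1R,3aS,7aS)-4,4,7a-trimethyloctahydro-1H-inden-1-yl]ethenyl}butyl acetate | C=C([C@H]1CC[C@H]2C(C)(C)CCC[C@]12C)[C@H](COC(C)=O)CC=O | intermediate
30 | ethyl glyoxylate | CCOC(=O)C=O | starting material
31 | ethyl (2R,3S,4R)-4-(acetoxymethyl)-3-formyl-2-hydroxy-5-[(1R,3aS,7aS)-4,4,7a-trimethyloctahydro-1H-inden-1-yl]hex-5-enoate | C=C([C@H]1CC[C@H]2C(C)(C)CCC[C@]12C)[C@H](COC(C)=O)[C@H](C=O)[C@@H](O)C(=O)OCC | intermediate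
32 | ethyl (2R,3R,4R)-4-(acetoxymethyl)-2-hydroxy-3-(hydroxymethyl)-5-[(1R,3aS,7aS)-4,4,7a-trimethyloctahydro-1H-inden-1-yl]hex-5-enoate | C=C([C@H]1CC[C@H]2C(C)(C)CCC[C@]12C)[C@H](COC(C)=O)[C@H](CO)[C@@H](O)C(=O)OCC | intermediate (not isolated)
33 | (2R)-2-[(3R,4R)-4-hydroxy-5-oxooxolan-3-yl]-3-[(1R,3aS,7aS)-4,4,7a-trimethyloctahydro-1H-inden-1-yl]but-3-en-1-yl acetate | C=C([C@H]1CC[C@H]2C(C)(C)CCC[C@]12C)[C@H](COC(C)=O)[C@@H]1COC(=O)[C@@H]1O | target

**Step count**
Total: 15 steps. Longest linear sequence: 15 steps (from 1).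

**Steps most likely to fail**

Step 4 (Proposed new method). The tertiary radical may be reduced before it is captured (net hydrogenation of the isopropenyl group), alkoxide may consume the vinylphosphonium salt by conjugate addition, or the ylide may close slowly onto the hindered aldehyde. The fallback sets out from 8 and separates the two bond formations. Iron-mediated reductive coupling of 8 with phenyl vinyl sulfone (Fe(acac)3, PhSiH3, EtOH, 60 °C) should give the sulfone aldehyde F1. LiN(iPr)2 at −78 °C should close the ring by addition of the α-sulfonyl carbanion to the aldehyde, and acetic anhydride traps the alkoxide as the β-acetoxy sulfone F2. Julia-type reductive elimination with Na(Hg) in buffered MeOH returns to the route at 12.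

Step 11. Transmetalation and insertion of the hindered, α-branched alkenyl group may be slower than protodeboronation, and the C1 stereocentre next to the reacting carbon may erode the facial control of the ligand. The fallback sets out from 22 and uses an allylic substitution in place of the conjugate addition. Commercial (Z)-but-2-ene-1,4-diol is monoacetylated to (Z)-4-hydroxybut-2-en-1-yl acetate F3 and phosphorylated with ClP(O)(OEt)2 to the allylic phosphate F4. Enantioselective SN2' substitution of F4 with 22 (CuCl, chiral sulfonate-bearing NHC ligand, NaOMe, THF) should give the branched diene acetate F5. Hydroboration of the monosubstituted vinyl group with disiamylborane and NaBO3·4H2O work-up gives the alcohol F6, and Dess–Martin oxidation returns to the route at 29.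

Step 14. Enamine formation from the hindered β-branched aldehyde may be slow, self-condensation may compete, and the anti and facial selectivity may drop in a mismatched pairing. The fallback sets out from 24 and replaces enamine catalysis by a Lewis-acid-catalysed Mukaiyama aldol. Opening of 24 with EtSH/AlMe3 gives the hydroxy thioester F7, and acetylation gives the acetoxy thioester F8. LiN(SiMe3)2 and Me3SiCl give the (Z)-silyl ketene thioacetal F9. An anti-selective aldol addition to 30, catalysed by Sn(OTf)2 with a chiral bis(oxazolinyl)pyridine ligand, should give the thioester F10. Fukuyama reduction (Et3SiH, Pd/C, acetone) returns to the route at 31.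

**Further compounds**
F1 | step 4 | (6R,7S)-6-methyl-7-[2-methyl-4-(phenylsulfonyl)butan-2-yl]-1,4-dioxaspiro[4.4]nonane-6-carbaldehyde | C1COC2(O1)CC[C@@H](C(C)(C)CCS(=O)(=O)c3ccccc3)[C@]2(C)C=O
F2 | step 4 | 7'-acetoxy-6'-(phenylsulfonyl) derivative of ketal 13 (trans-fused, mixture at C6' and C7') | C1COC2(O1)CC[C@H]3C(C)(C)CC(S(=O)(=O)c4ccccc4)C(OC(C)=O)[C@]23C
F3 | step 11 | (Z)-4-hydroxybut-2-en-1-yl acetate | CC(=O)OC/C=C\CO
F4 | step 11 | (Z)-4-[(diethoxyphosphoryl)oxy]but-2-en-1-yl acetate | CCOP(=O)(OCC)OC/C=C\COC(C)=O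
F5 | step 11 | (2R)-2-{1-[(1R,3aS,7aS)-4,4,7a-trimethyloctahydro-1H-inden-1-yl]ethenyl}but-3-en-1-yl acetate | C=C([C@H]1CC[C@H]2C(C)(C)CCC[C@]12C)[C@H](COC(C)=O)C=C
F6 | step 11 | (2R)-4-hydroxy-2-{1-[(1R,3aS,7aS)-4,4,7a-trimethyloctahydro-1H-inden-1-yl]ethenyl}butyl acetate | C=C([C@H]1CC[C@H]2C(C)(C)CCC[C@]12C)[C@H](COC(C)=O)CCO
F7 | step 14 | S-ethyl (3R)-4-hydroxy-3-{1-[(1R,3aS,7aS)-4,4,7a-trimethyloctahydro-1H-inden-1-yl]ethenyl}butanethioate | C=C([C@H]1CC[C@H]2C(C)(C)CCC[C@]12C)[C@H](CO)CC(=O)SCC
F8 | step 14 | S-ethyl (3R)-4-acetoxy-3-{1-[(1R,3aS,7aS)-4,4,7a-trimethyloctahydro-1H-inden-1-yl]ethenyl}butanethioate | C=C([C@H]1CC[C@H]2C(C)(C)CCC[C@]12C)[C@H](COC(C)=O)CC(=O)SCC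
F9 | step 14 | (Z)-trimethylsilyl ketene thioacetal of F8 | C=C([C@H]1CC[C@H]2C(C)(C)CCC[C@]12C)[C@H](COC(C)=O)/C=C(/O[Si](C)(C)C)SCC
F10 | step 14 | ethyl (2R,3S,4R)-4-(acetoxymethyl)-3-[(ethylsulfanyl)carbonyl]-2-hydroxy-5-[(1R,3aS,7aS)-4,4,7a-trimethyloctahydro-1H-inden-1-yl]hex-5-enoate | C=C([C@H]1CC[C@H]2C(C)(C)CCC[C@]12C)[C@H](COC(C)=O)[C@H](C(=O)SCC)[C@@H](O)C(=O)OCC
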